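Early on, Monday's and Thursday's runs read 14.8% and 15.7% of target at 30.0 min, with c(coupling partner) charged at 0.17 M and 0.70 M. Both runs hold catalyst and ligand charges fixed, so neither shows an order in catalyst.

all flasks: substrate 0.50 M; free catalyst 2.5 mM; added ligand 3.9 mM

| flask | coupling partner | remark |
|---|---|---|
| Monday's | 0.17 M | run made earlier |
| Thursday's | 0.70 M | run made earlier |
| flask | 0.350 M |  |

| run | time / min | target / % | substrate / % |
|---|---|---|---|
| Monday's | 2.50 | 0.6 | 98.7 |
| Monday's | 4.00 | 0.8 | 97.1 |
| Monday's | 6.00 | 3.4 | 96.4 |
| Monday's | 10.0 | 5.6 | 95.0 |
| Monday's | 20.0 | 12.3 | 88.3 |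
| Monday's | 30.0 | 14.8 | 82.1 |
| Thursday's | 2.00 | 1.5 | 100.3 |
| Thursday's | 6.00 | 3.1 | 96.7 |
| Thursday's | 10.0 | 6.8 | 93.1 |
| Thursday's | 15.0 | 8.0 | 91.3 |
| Thursday's | 25.0 | 12.6 | 87.0 |
| Thursday's | 30.0 | 15.7 | 83.2 |

(each reading ± 1 percentage point)

- apparent order in free catalyst when 30% of the substrate are converted (percent change of the rate of making target for one percent more free catalyst charged)
- factor on the rate of making target when 30% of the substrate are converted if free catalyst is charged twice over

- on the list of suspects stand: substrate + free catalyst <-> catalyst intermediate A; catalyst intermediate B -> free catalyst + target; coupling partner + catalyst intermediate A -> catalyst intermediate B; free catalyst + added ligand <-> idle complex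
- no earlier run changes the charge of free catalyst; that part of a forecast is a guess

This reckoning takes the rate as proportional to c(free catalyst) and lets binding to added ligand bend that proportion. Follow one catalyst molecule: p is its chance of sitting in idle complex, the off-cycle form. A ligand molecule is then bound with chance ρ·p, where ρ = c(free catalyst charged)/c(added ligand charged) = 0.641. Differentiating the binding balance gives the apparent order as 1/(1 − ρ·p·p). This runs from 1 at p = 0 to 2.79 at p = 1. The readings show target and substrate, not p, so p = 0.5 is a guess; it gives an order of 1.19 and, with that order held over a doubling, a factor of 2.28.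

The forecast stands higher, with order 1.4 and factor 2.8, on the ground that “extra catalyst titrates the ligand”.

When 30% of the substrate are converted, the flask gives order 1.2 and factor 2.46.

    substrate + free catalyst ⇌ catalyst intermediate A (K = 4.40 /M, k = 7.50 /M/min)
    catalyst intermediate B → free catalyst + target (k = 8.10 /min)
    coupling partner + catalyst intermediate A → catalyst intermediate B (k = 1200 /M/min)
    free catalyst + added ligand ⇌ idle complex, settled at all times (K = 640 /M)

At 25.0 min, before the 57.9 min at which 30% stand converted, the flask holds 53.8% of the catalyst charged in idle complex. With ρ, that share gives an order of 1.23 for that moment.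

(The numbers in the tables stem from a simulated flask on assumed constants, noise included.)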